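The readings were generated by integration from invented constants; scatter was added.

- The easy step is the fall of the starting material, which stands at 33 % in the alpha run and 34 % in the epsilon run at 15.0 min, although the epsilon charge is 8.94 times the alpha charge; read as first-order, epsilon gives 0.0719 /min, so the supply of converted material by 20 min is 76.3 % of the charge.

| flask | starting material | first nucleophile | solid second nucleophile | remark | time |
|---|---|---|---|---|---|
| alpha | 4.7 mM | 14 mM | 20 mM | run made earlier |  |
| epsilon | 42 mM | 14 mM | 20 mM | run made earlier |  |
| zeta | 20 mM | 25 mM | 20 mM | run made earlier |  |
| Thursday's | 40 mM | 14.0 mM | 5.00 mM |  | 20 min |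
| Saturday's | 20 mM | 14.0 mM | 20.0 mM |  | 20 min |
| Sunday's | 60 mM | 14.0 mM | 80.0 mM |  | 20 min |
| Wednesday's | 12 mM | 40.0 mM | 20.0 mM |  | 20 min |
| Tuesday's | 6.0 mM | 8.00 mM | 80.0 mM |  | 20 min |

- alpha (time / min: target / %, starting material / %): 2.00: 5, 87; 5.00: 22, 70; 10.0: 42, 51; 15.0: 55, 33
- epsilon (time / min: target / %, starting material / %): 2.00: 8, 85; 5.00: 19, 67; 10.0: 30, 50; 15.0: 35, 34
- zeta (time / min: target / %, starting material / %): 4.00: 18, 75; 8.00: 36, 58; 10.0: 43, 53; 15.0: 58, 32

(readings scatter by 2 percentage points)

- the analysis behind the earlier runs scatters by 2 percentage points, standard deviation
- at the start none of the solid second nucleophile is in solution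

1. the flasks by amount of target, in percent of the starting material charged, highest first, at 20 min (Thursday's / Saturday's / Sunday's / Wednesday's / Tuesday's)
2. the amount of target, in percent of the starting material charged of the flask you put first, at 20 min
3. the amount of target, in percent of the starting material charged of the flask you put last, at 20 min

- In the epsilon run at 15.0 min, the starting material has lost 27.7 mM, but the target reads 14.7 mM against 14 mM of first nucleophile, which is 1.05 turnovers on a reading with a scatter of 2 percentage points, so this reckoning counts first nucleophile as the limiting reagent, taken up one for one.
- Sunday's then has a ceiling, the first nucleophile charge divided by the starting material charge, of 23.3 %, and the committed low is that figure, since its supply of 45.8 mM is more than its 14.0 mM of first nucleophile.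
- The same ceiling is 35.0 % for Thursday's and 70.0 % for Saturday's, whereas Wednesday's and Tuesday's have ceilings of 333 % and 133 %, above the supply, and Wednesday's ceiling is higher than Tuesday's, so this reckoning, which takes the lower of ceiling and supply for each flask and puts the higher ceiling first where both flasks stand at the supply, ranks Wednesday's, Tuesday's, Saturday's, Thursday's, Sunday's.
- The weak link is the assumption that target follows the supply at once: in the alpha run at 15.0 min, 12.0 % of the charge appears in neither reading, and if this pool is made as fast as it is captured, with 11.4 mM of first nucleophile left, the reading gives a capture constant of 17.3 /M/min.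
- Wednesday's keeps about 30.8 mM of first nucleophile at 20 min, so its pool is 3.19 % and the committed top is 73.1 %.
- The forecast, which differs from this reckoning, gives Tuesday's > Sunday's > Wednesday's > Saturday's > Thursday's, with 74 % at the top and 11 % at the bottom, on the ground that “that nucleophile is not consumed”.
- The flask gives Wednesday's > Tuesday's > Saturday's > Thursday's > Sunday's.

    first nucleophile + intermediate → target (k = 46.2 /M/min)
    second nucleophile + intermediate → other capture product (k = 10.6 /M/min)
    starting material → intermediate (k = 0.0705 /min)
    solid second nucleophile ⇌ second nucleophile, rate k4*(cs4 - [second nucleophile]) while solid is left; crystals form when [second nucleophile] > cs4 (solubility = 6.60 mM, k = 0.0247 /min)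

- Sunday's gives 23.3 % against its ceiling of 23.3 %, with its first nucleophile at 0 % of its own charge, Wednesday's gives 73.8 %, and the forecast and the flask part on first nucleophile, which the forecast held to be unconsumed. The same flask as Sunday's with 150 mM of starting material holds 0.0933 equiv of first nucleophile to starting material, so its ceiling is 9.33 %; at 20.0 min its first nucleophile stands at 0 % of its own charge, its intermediate at 64.3 % of the starting material charged, and its target at 9.33 %.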